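**Retrosynthetic overview**
1. Target 28 ← protected diester 27 by one Lewis-acid step (3 Bn and t-Bu off); the (E)-butenedioate comes from enal 25, made by aldol condensation of aldehyde 22 with tert-butyl glyoxylate.
2. Isochromanone 21/22 ← lactonisation of a C3–OH onto the ortho methyl benzoate; C3–O comes from malonate hydroxylation, then dealkoxycarbonylation and trans equilibration.
3. C4 stereocentre ← key intermolecular asymmetric Michael addition of dimethyl malonate to cinnamaldehyde 14 (iminium catalysis).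
4. Enal 14 ← 1,2,4-triacetoxybenzene by benzylation, bromination, Br-directed ortho-lithiation/formylation, Br→CO2Me and a two-carbon Wittig homologation.
5. Rings: the arene is bought; the lactone (step 11) is the only ring formed.

Assumption: core numbering is that of isochroman-1-one (C3 carries CO2Me, C4 the butenedioate); tert-butyl glyoxylate, phosphonium salt 11 and the (S)-diarylprolinol silyl ether catalyst are bought.

**Route**

Step 1
Reactants: 1 1,2,4-triacetoxybenzene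
Product: 3 1,2,4-tris(benzyloxy)benzene, via benzene-1,2,4-triol 2 (not isolated)
Conditions: BnBr (3.6 eq), K2CO3 (6 eq), MeOH (6 eq), DMF, N2, 60 °C
Reagents that add atoms: benzyl bromide, BrCc1ccccc1
Why: K2CO3/MeOH transesterifies the aryl acetates and the phenoxides are benzylated at once (Williamson ether synthesis), so the air-sensitive triol is never handled.

Step 2
Reactants: 3 1,2,4-tris(benzyloxy)benzene
Product: 4 1-bromo-2,4,5-tris(benzyloxy)benzene
Conditions: NBS (1.05 eq), MeCN, 0 °C → rt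
Reagents that add atoms: N-bromosuccinimide, O=C1CCC(=O)N1Br
Why: Electrophilic aromatic bromination goes to C5, the only free position that is para to one OBn, ortho to another and not flanked on both sides.

Step 3
Reactants: 4 1-bromo-2,4,5-tris(benzyloxy)benzene
Product: 6 2-bromo-3,5,6-tris(benzyloxy)benzaldehyde, via aryllithium 5 (not isolated)
Conditions: LDA (1.15 eq), THF, −78 °C; DMF (3 eq), −78 → 0 °C; aq. HCl
Reagents that add atoms: N,N-dimethylformamide, CN(C)C=O
Why: Directed ortho-lithiation: LDA removes only the proton flanked by Br and OBn (too weak for the H between two OBn; −78 °C avoids benzyne), and DMF formylates the aryllithium (Bouveault).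

Step 4
Reactants: 6 2-bromo-3,5,6-tris(benzyloxy)benzaldehyde
Product: 7 2-[2-bromo-3,5,6-tris(benzyloxy)phenyl]-1,3-dioxolane
Conditions: HOCH2CH2OH (5 eq), TsOH·H2O (5 mol %), PhMe, reflux, Dean–Stark
Reagents that add atoms: ethane-1,2-diol, OCCO
Why: Acetalisation masks the aldehyde against butyllithium in the next step.

Step 5
Reactants: 7 2-[2-bromo-3,5,6-tris(benzyloxy)phenyl]-1,3-dioxolane
Product: 9 methyl 3,4,6-tris(benzyloxy)-2-(1,3-dioxolan-2-yl)benzoate, via aryllithium 8 (not isolated)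
Conditions: n-BuLi (1.05 eq), THF, −78 °C; ClCO2Me (2 eq), −78 °C → rt
Reagents that add atoms: methyl chloroformate, COC(=O)Cl
Why: Bromine–lithium exchange outruns any deprotonation at −78 °C and the 2-(dioxolanyl)aryllithium is acylated by the chloroformate.

Step 6
Reactants: 9 methyl 3,4,6-tris(benzyloxy)-2-(1,3-dioxolan-2-yl)benzoate
Product: 10 methyl 3,4,6-tris(benzyloxy)-2-formylbenzoate
Conditions: 2 M HCl, THF, rt
Reagents that add atoms: water, O
Why: Acid-catalysed acetal hydrolysis; the di-ortho-substituted methyl benzoate is inert to dilute acid.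

Step 7
Reactants: 10 methyl 3,4,6-tris(benzyloxy)-2-formylbenzoate; 11 (1,3-dioxolan-2-ylmethyl)triphenylphosphonium bromide
Product: 14 methyl 3,4,6-tris(benzyloxy)-2-[(E)-3-oxoprop-1-enyl]benzoate, via phosphorus ylide 12 (not isolated), via vinyl dioxolane 13 (not isolated)
Conditions: 11 (1.5 eq), LiOMe (1.6 eq), DMF, 80 °C; then 1 M HCl, THF, rt
Reagents that add atoms: water, O
Why: Wittig olefination with a reactive ylide copes with the hindered aldehyde and cannot over-homologate; acid hydrolysis of the vinyl acetal gives, and equilibrates to, the E-enal, and methoxide is harmless to the methyl ester.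

Step 8
Reactants: 14 methyl 3,4,6-tris(benzyloxy)-2-[(E)-3-oxoprop-1-enyl]benzoate; 15 dimethyl malonate
Product: 16 dimethyl 2-[(1R)-3-oxo-1-[2,3,5-tris(benzyloxy)-6-(methoxycarbonyl)phenyl]propyl]propanedioate
Conditions: 15 (3 eq), (S)-2-{bis[3,5-bis(trifluoromethyl)phenyl](trimethylsilyloxy)methyl}pyrrolidine (20 mol %), EtOH, 0 °C → rt
Reagents that add atoms: none
Why: Iminium-catalysed asymmetric Michael addition (Jørgensen–Hayashi): the (S)-catalyst gives the E, s-trans iminium ion with one face blocked by the CAr2OTMS group, so malonate adds to the other face of C-β and sets the benzylic centre R (future C4).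

Step 9
Reactants: 16 dimethyl 2-[(1R)-3-oxo-1-[2,3,5-tris(benzyloxy)-6-(methoxycarbonyl)phenyl]propyl]propanedioate
Product: 17 dimethyl 2-[(1R)-2-(1,3-dioxolan-2-yl)-1-[2,3,5-tris(benzyloxy)-6-(methoxycarbonyl)phenyl]ethyl]propanedioate
Conditions: HOCH2CH2OH (5 eq), PPTS (10 mol %), benzene, reflux, Dean–Stark
Reagents that add atoms: ethane-1,2-diol, OCCO
Why: Acetalisation removes the enolisable aldehyde before the base and heat of steps 10 and 11; the β-stereocentre is not affected.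

Step 10
Reactants: 17 dimethyl 2-[(1R)-2-(1,3-dioxolan-2-yl)-1-[2,3,5-tris(benzyloxy)-6-(methoxycarbonyl)phenyl]ethyl]propanedioate
Product: 19 dimethyl 2-[(1S)-2-(1,3-dioxolan-2-yl)-1-[2,3,5-tris(benzyloxy)-6-(methoxycarbonyl)phenyl]ethyl]-2-hydroxypropanedioate, via potassium enolate 18 (not isolated)
Conditions: KHMDS (1.1 eq), THF, −78 °C; 2-(phenylsulfonyl)-3-phenyloxaziridine (1.3 eq), −78 → −40 °C; AcOH
Reagents that add atoms: 2-(phenylsulfonyl)-3-phenyloxaziridine, O=S(=O)(c1ccccc1)N1OC1c1ccccc1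
Why: Davis oxidation of the malonate enolate, the only site deprotonated (pKa about 13); the new carbinol carbon is not stereogenic and the descriptor change R→S is only a priority change.

Step 11
Reactants: 19 dimethyl 2-[(1S)-2-(1,3-dioxolan-2-yl)-1-[2,3,5-tris(benzyloxy)-6-(methoxycarbonyl)phenyl]ethyl]-2-hydroxypropanedioate
Product: 21 methyl (3S,4S)-5,6,8-tris(benzyloxy)-4-(1,3-dioxolan-2-ylmethyl)-1-oxo-3,4-dihydro-1H-isochromene-3-carboxylate, via hydroxy ester 20 (not isolated)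
Conditions: LiCl (3 eq), H2O (3 eq), DMSO, 130 °C; then DBU (0.5 eq), MeCN, 60 °C
Reagents that add atoms: none
Why: Krapcho dealkoxycarbonylation, then lactonisation onto the ortho methyl benzoate (the only ester in reach, the side chain being an acetal) and DBU epimerisation of C3–H give the thermodynamic trans lactone, so 3S is set relative to C4 by thermodynamic control (the C4 group is pushed pseudo-axial by the peri C5–OBn and CO2Me sits anti to it).

Step 12
Reactants: 21 methyl (3S,4S)-5,6,8-tris(benzyloxy)-4-(1,3-dioxolan-2-ylmethyl)-1-oxo-3,4-dihydro-1H-isochromene-3-carboxylate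
Product: 22 methyl (3S,4S)-5,6,8-tris(benzyloxy)-1-oxo-4-(2-oxoethyl)-3,4-dihydro-1H-isochromene-3-carboxylate
Conditions: 2 M HCl, THF, 40 °C
Reagents that add atoms: water, O
Why: Acetal hydrolysis under conditions that do not enolise C3 or open the lactone.

Step 13
Reactants: 22 methyl (3S,4S)-5,6,8-tris(benzyloxy)-1-oxo-4-(2-oxoethyl)-3,4-dihydro-1H-isochromene-3-carboxylate; 23 tert-butyl glyoxylate
Product: 25 tert-butyl (2E)-3-formyl-3-[(3S,4R)-5,6,8-tris(benzyloxy)-3-(methoxycarbonyl)-1-oxo-3,4-dihydro-1H-isochromen-4-yl]prop-2-enoate, via aldol adduct 24 (not isolated)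
Conditions: 23 (1.5 eq), pyrrolidine (20 mol %), PhCO2H (20 mol %), PhMe, 4 Å MS, rt → 50 °C
Reagents that add atoms: none
Why: Enamine-mediated crossed aldol condensation: only 22 can form an enamine and glyoxylate is a non-enolisable acceptor; dehydration through the conjugated iminium ion puts CO2tBu anti to the formyl carbon (E), and nothing basic enough to touch C3–H or C4–H is present.

Step 14
Reactants: 25 tert-butyl (2E)-3-formyl-3-[(3S,4R)-5,6,8-tris(benzyloxy)-3-(methoxycarbonyl)-1-oxo-3,4-dihydro-1H-isochromen-4-yl]prop-2-enoate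
Product: 26 (2E)-4-tert-butoxy-4-oxo-2-[(3S,4R)-5,6,8-tris(benzyloxy)-3-(methoxycarbonyl)-1-oxo-3,4-dihydro-1H-isochromen-4-yl]but-2-enoic acid
Conditions: NaClO2, NaH2PO4, 2-methyl-2-butene, t-BuOH/H2O, 0 °C → rt
Reagents that add atoms: sodium chlorite, [Na+].[O-]Cl=O
Why: Pinnick oxidation turns the enal into the acid without changing alkene geometry or stereocentres; the scavenger protects the electron-rich arene from HOCl.

Step 15
Reactants: 26 (2E)-4-tert-butoxy-4-oxo-2-[(3S,4R)-5,6,8-tris(benzyloxy)-3-(methoxycarbonyl)-1-oxo-3,4-dihydro-1H-isochromen-4-yl]but-2-enoic acid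
Product: 27 4-tert-butyl 1-methyl (2E)-2-[(3S,4R)-5,6,8-tris(benzyloxy)-3-(methoxycarbonyl)-1-oxo-3,4-dihydro-1H-isochromen-4-yl]but-2-enedioate
Conditions: MeI (1.5 eq), KHCO3 (2 eq), DMF, rt
Reagents that add atoms: iodomethane, CI
Why: SN2 O-methylation of the carboxylate; bicarbonate is too weak to deprotonate C3–H or the γ C4–H, so there is no alkene migration or E1cB ring opening (diazoalkanes are avoided because they add to fumarates).

Step 16
Reactants: 27 4-tert-butyl 1-methyl (2E)-2-[(3S,4R)-5,6,8-tris(benzyloxy)-3-(methoxycarbonyl)-1-oxo-3,4-dihydro-1H-isochromen-4-yl]but-2-enedioate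
Product: 28 (2E)-4-methoxy-4-oxo-3-[(3S,4R)-5,6,8-trihydroxy-3-(methoxycarbonyl)-1-oxo-3,4-dihydro-1H-isochromen-4-yl]but-2-enoic acid (target)
Conditions: BCl3 (10 eq), C6HMe5 (10 eq), CH2Cl2, −78 → −20 °C; then H2O
Reagents that add atoms: none
Why: Lewis-acid dealkylation with pentamethylbenzene as cation scavenger removes the three benzyl ethers and the tert-butyl ester at low temperature and leaves methyl esters, lactone and E-alkene alone; hydrogenolysis is excluded by the alkene.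

**Compound list**
1 | 1,2,4-triacetoxybenzene | CC(=O)Oc1ccc(OC(C)=O)c(OC(C)=O)c1 | starting material
2 | benzene-1,2,4-triol (as phenoxide in situ) | Oc1ccc(O)c(O)c1 | intermediate (not isolated)
3 | 1,2,4-tris(benzyloxy)benzene | c1cc(OCc2ccccc2)c(OCc2ccccc2)cc1OCc1ccccc1 | intermediate
4 | 1-bromo-2,4,5-tris(benzyloxy)benzene | Brc1cc(OCc2ccccc2)c(OCc2ccccc2)cc1OCc1ccccc1 | intermediate
5 | [2-bromo-3,5,6-tris(benzyloxy)phenyl]lithium | [Li]c1c(Br)c(OCc2ccccc2)cc(OCc2ccccc2)c1OCc1ccccc1 | intermediate (not isolated)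
6 | 2-bromo-3,5,6-tris(benzyloxy)benzaldehyde | O=Cc1c(Br)c(OCc2ccccc2)cc(OCc2ccccc2)c1OCc1ccccc1 | intermediate
7 | 2-[2-bromo-3,5,6-tris(benzyloxy)phenyl]-1,3-dioxolane | Brc1c(OCc2ccccc2)cc(OCc2ccccc2)c(OCc2ccccc2)c1C1OCCO1 | intermediate
8 | [3,5,6-tris(benzyloxy)-2-(1,3-dioxolan-2-yl)phenyl]lithium | [Li]c1c(OCc2ccccc2)cc(OCc2ccccc2)c(OCc2ccccc2)c1C1OCCO1 | intermediate (not isolated)
9 | methyl 3,4,6-tris(benzyloxy)-2-(1,3-dioxolan-2-yl)benzoate | COC(=O)c1c(OCc2ccccc2)cc(OCc2ccccc2)c(OCc2ccccc2)c1C1OCCO1 | intermediate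
10 | methyl 3,4,6-tris(benzyloxy)-2-formylbenzoate | COC(=O)c1c(OCc2ccccc2)cc(OCc2ccccc2)c(OCc2ccccc2)c1C=O | intermediate
11 | (1,3-dioxolan-2-ylmethyl)triphenylphosphonium bromide | [Br-].C(C1OCCO1)[P+](c1ccccc1)(c1ccccc1)c1ccccc1 | starting material
12 | (1,3-dioxolan-2-ylmethylidene)triphenylphosphorane | C(C1OCCO1)=P(c1ccccc1)(c1ccccc1)c1ccccc1 | intermediate (not isolated)
13 | methyl 3,4,6-tris(benzyloxy)-2-[2-(1,3-dioxolan-2-yl)ethenyl]benzoate (E/Z mixture) | COC(=O)c1c(OCc2ccccc2)cc(OCc2ccccc2)c(OCc2ccccc2)c1C=CC1OCCO1 | intermediate (not isolated)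
14 | methyl 3,4,6-tris(benzyloxy)-2-[(E)-3-oxoprop-1-enyl]benzoate | COC(=O)c1c(OCc2ccccc2)cc(OCc2ccccc2)c(OCc2ccccc2)c1/C=C/C=O | intermediate
15 | dimethyl malonate | COC(=O)CC(=O)OC | starting material
16 | dimethyl 2-[(1R)-3-oxo-1-[2,3,5-tris(benzyloxy)-6-(methoxycarbonyl)phenyl]propyl]propanedioate | O=CC[C@H](C(C(=O)OC)C(=O)OC)c1c(OCc2ccccc2)c(OCc2ccccc2)cc(OCc2ccccc2)c1C(=O)OC | intermediate
17 | dimethyl 2-[(1R)-2-(1,3-dioxolan-2-yl)-1-[2,3,5-tris(benzyloxy)-6-(methoxycarbonyl)phenyl]ethyl]propanedioate | O1CCOC1C[C@H](C(C(=O)OC)C(=O)OC)c1c(OCc2ccccc2)c(OCc2ccccc2)cc(OCc2ccccc2)c1C(=O)OC | intermediate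
18 | potassium enolate of 17 | [K+].O1CCOC1C[C@H](C(C(=O)OC)=C([O-])OC)c1c(OCc2ccccc2)c(OCc2ccccc2)cc(OCc2ccccc2)c1C(=O)OC | intermediate (not isolated)
19 | dimethyl 2-[(1S)-2-(1,3-dioxolan-2-yl)-1-[2,3,5-tris(benzyloxy)-6-(methoxycarbonyl)phenyl]ethyl]-2-hydroxypropanedioate | O1CCOC1C[C@H](C(O)(C(=O)OC)C(=O)OC)c1c(OCc2ccccc2)c(OCc2ccccc2)cc(OCc2ccccc2)c1C(=O)OC | intermediate
20 | methyl 3,4,6-tris(benzyloxy)-2-[(2S)-1-(1,3-dioxolan-2-yl)-3-hydroxy-4-methoxy-4-oxobutan-2-yl]benzoate (both carbinol epimers) | O1CCOC1C[C@H](C(O)C(=O)OC)c1c(OCc2ccccc2)c(OCc2ccccc2)cc(OCc2ccccc2)c1C(=O)OC | intermediate (not isolated)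
21 | methyl (3S,4S)-5,6,8-tris(benzyloxy)-4-(1,3-dioxolan-2-ylmethyl)-1-oxo-3,4-dihydro-1H-isochromene-3-carboxylate | O1CCOC1C[C@H]1c2c(OCc3ccccc3)c(OCc3ccccc3)cc(OCc3ccccc3)c2C(=O)O[C@@H]1C(=O)OC | intermediate
22 | methyl (3S,4S)-5,6,8-tris(benzyloxy)-1-oxo-4-(2-oxoethyl)-3,4-dihydro-1H-isochromene-3-carboxylate | O=CC[C@H]1c2c(OCc3ccccc3)c(OCc3ccccc3)cc(OCc3ccccc3)c2C(=O)O[C@@H]1C(=O)OC | intermediate
23 | tert-butyl glyoxylate | O=CC(=O)OC(C)(C)C | starting material
24 | tert-butyl 3-formyl-2-hydroxy-3-[(3S,4S)-5,6,8-tris(benzyloxy)-3-(methoxycarbonyl)-1-oxo-3,4-dihydro-1H-isochromen-4-yl]propanoate (diastereomer mixture) | O=CC(C(O)C(=O)OC(C)(C)C)[C@H]1c2c(OCc3ccccc3)c(OCc3ccccc3)cc(OCc3ccccc3)c2C(=O)O[C@@H]1C(=O)OC | intermediate (not isolated)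
25 | tert-butyl (2E)-3-formyl-3-[(3S,4R)-5,6,8-tris(benzyloxy)-3-(methoxycarbonyl)-1-oxo-3,4-dihydro-1H-isochromen-4-yl]prop-2-enoate | O=C/C(=C/C(=O)OC(C)(C)C)[C@H]1c2c(OCc3ccccc3)c(OCc3ccccc3)cc(OCc3ccccc3)c2C(=O)O[C@@H]1C(=O)OC | intermediate
26 | (2E)-4-tert-butoxy-4-oxo-2-[(3S,4R)-5,6,8-tris(benzyloxy)-3-(methoxycarbonyl)-1-oxo-3,4-dihydro-1H-isochromen-4-yl]but-2-enoic acid | OC(=O)/C(=C/C(=O)OC(C)(C)C)[C@H]1c2c(OCc3ccccc3)c(OCc3ccccc3)cc(OCc3ccccc3)c2C(=O)O[C@@H]1C(=O)OC | intermediate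
27 | 4-tert-butyl 1-methyl (2E)-2-[(3S,4R)-5,6,8-tris(benzyloxy)-3-(methoxycarbonyl)-1-oxo-3,4-dihydro-1H-isochromen-4-yl]but-2-enedioate | COC(=O)/C(=C/C(=O)OC(C)(C)C)[C@H]1c2c(OCc3ccccc3)c(OCc3ccccc3)cc(OCc3ccccc3)c2C(=O)O[C@@H]1C(=O)OC | intermediate
28 | (2E)-4-methoxy-4-oxo-3-[(3S,4R)-5,6,8-trihydroxy-3-(methoxycarbonyl)-1-oxo-3,4-dihydro-1H-isochromen-4-yl]but-2-enoic acid | COC(=O)/C(=C/C(=O)O)[C@H]1c2c(O)c(O)cc(O)c2C(=O)O[C@@H]1C(=O)OC | target

**Totals**
Total steps: 16. Longest linear sequence: 16 steps (1 → 28); 11, 15 and 23 are bought.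

**Steps most likely to fail, with fallbacks**

Step 8 (Michael addition to a di-ortho-substituted cinnamaldehyde; rate and ee may drop). The fallback sets out from 10 and returns at 16. Knoevenagel condensation of 10 with 15 (piperidine, AcOH, benzene, reflux) gives dimethyl 2-{[2,3,5-tris(benzyloxy)-6-(methoxycarbonyl)phenyl]methylidene}propanedioate F1. A Cu(OTf)2/t-Bu-bis(oxazoline)-catalysed Mukaiyama–Michael addition of 1-(ethylthio)-1-(trimethylsilyloxy)ethene (HFIP, CH2Cl2, −78 °C; ligand enantiomer chosen for the R centre) gives dimethyl 2-[(1R)-3-(ethylsulfanyl)-3-oxo-1-[2,3,5-tris(benzyloxy)-6-(methoxycarbonyl)phenyl]propyl]propanedioate F2. Fukuyama reduction (Et3SiH, Pd/C, acetone) turns the thioester into aldehyde 16. Here the acceptor is activated by two-point binding to a chiral Lewis acid and no longer by an amine.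

Step 11 (the trans:cis ratio at C3 rests on thermodynamics). The fallback sets out from 17 and returns at 21 through 20. Krapcho dealkoxycarbonylation of 17 (LiCl, H2O, DMSO, 130 °C) gives methyl 3,4,6-tris(benzyloxy)-2-[(2R)-1-(1,3-dioxolan-2-yl)-4-methoxy-4-oxobutan-2-yl]benzoate F3. Its potassium enolate (KHMDS, −78 °C) is hydroxylated under reagent control with the matched enantiomer of (camphorsulfonyl)oxaziridine to give one epimer of 20, which is lactonised without epimerisation (2-hydroxypyridine, PhMe, 100 °C) to 21. C3 is then set kinetically and not by equilibration.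

Step 13 (incomplete dehydration or E/Z mixtures in the amine-catalysed condensation). The fallback sets out from 22 and returns at 25 through 24. TBSOTf/Et3N (CH2Cl2, 0 °C) converts 22 into methyl (3S,4S)-5,6,8-tris(benzyloxy)-4-[2-(tert-butyldimethylsilyloxy)ethenyl]-1-oxo-3,4-dihydro-1H-isochromene-3-carboxylate F4. A BF3·OEt2-mediated Mukaiyama aldol with 23 (CH2Cl2, −78 °C) gives aldol adduct 24, which is isolated and dehydrated separately (TsOH, PhMe, 60 °C) to 25. C–C bond formation and elimination are thus decoupled and run under Lewis or Brønsted acid without any amine.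

**Further compounds**
F1 | step 8 | dimethyl 2-{[2,3,5-tris(benzyloxy)-6-(methoxycarbonyl)phenyl]methylidene}propanedioate | COC(=O)C(=Cc1c(OCc2ccccc2)c(OCc2ccccc2)cc(OCc2ccccc2)c1C(=O)OC)C(=O)OC
F2 | step 8 | dimethyl 2-[(1R)-3-(ethylsulfanyl)-3-oxo-1-[2,3,5-tris(benzyloxy)-6-(methoxycarbonyl)phenyl]propyl]propanedioate | CCSC(=O)C[C@H](C(C(=O)OC)C(=O)OC)c1c(OCc2ccccc2)c(OCc2ccccc2)cc(OCc2ccccc2)c1C(=O)OC
F3 | step 11 | methyl 3,4,6-tris(benzyloxy)-2-[(2R)-1-(1,3-dioxolan-2-yl)-4-methoxy-4-oxobutan-2-yl]benzoate | O1CCOC1C[C@H](CC(=O)OC)c1c(OCc2ccccc2)c(OCc2ccccc2)cc(OCc2ccccc2)c1C(=O)OC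
F4 | step 13 | methyl (3S,4S)-5,6,8-tris(benzyloxy)-4-[2-(tert-butyldimethylsilyloxy)ethenyl]-1-oxo-3,4-dihydro-1H-isochromene-3-carboxylate | CC(C)(C)[Si](C)(C)OC=C[C@H]1c2c(OCc3ccccc3)c(OCc3ccccc3)cc(OCc3ccccc3)c2C(=O)O[C@@H]1C(=O)OC
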